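Cuts, in order: the bond from the bridging CH2 to C8 of the chromanone (ring B), the CH2–ring A bond and the ring A acyl bond; then, in ring B, C4–C3 and O1–C2 of the pyranone, the formyl C–C bond and the phenol C–O bond.
Enabling feature: in ring B, C4 is bonded to arene carbon C4a and O1 to arene carbon C8a, and both lead (C4 through C3) to the gem-dimethyl carbon C2; this is the pattern left by an o-quinone methide (C4=C4a–C8a=O1) that has taken up isobutene (C3=C2).
Forward: 2,6-dimethoxytoluene is hydroxylated and ortho-formylated; the pyran ring, the only ring made, closes in the [4+2] step; C4 is then oxidised to the ketone and the phenols are freed.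
Ring A is made separately by acylation and aminomethylation of 2-methylphloroglucinol and is joined to C8 of ring B last, through its own o-quinone methide.
Stereochemistry: the target has no stereocentre; C4 of the cycloadduct forms as a racemate and becomes the carbonyl carbon in step 4.

Key step: step 3

Remark: the target is achiral, so chroman 10 is carried as the racemate; isobutene is handled as a condensed gas in a pressure tube.

Step 1
Reactants: 1 2,6-dimethoxytoluene; 2 bis(pinacolato)diboron
Product: 4 3,5-dimethoxy-4-methylphenol, via aryl pinacol boronate 3 (not isolated)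
Conditions: [Ir(OMe)(cod)]2 (1.5 mol %), dtbpy (3 mol %), B2pin2 (0.6 equiv), THF, 80 °C; then Oxone (2KHSO5·KHSO4·K2SO4), acetone/H2O, rt
Reagents that add atoms: potassium peroxymonosulfate (the active salt of Oxone), [K+].[O-]S(=O)(=O)OO; bis(pinacolato)diboron 2, CC1(C)OB(OC1(C)C)B1OC(C)(C)C(C)(C)O1 (boron group of intermediate 3 only)
Why: Iridium-catalysed C–H borylation is governed by sterics and should functionalise only the C–H para to the methyl group, the one position with no ortho substituent, after which Oxone oxidation of the C–B bond with retention of position delivers the symmetric phenol (one-pot arene borylation/oxidation).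

Step 2
Reactants: 4 3,5-dimethoxy-4-methylphenol
Product: 5 6-hydroxy-2,4-dimethoxy-3-methylbenzaldehyde
Conditions: MgCl2 (2 equiv), Et3N (4 equiv), (CH2O)n (6 equiv), MeCN, reflux; aq. HCl work-up
Reagents that add atoms: formaldehyde (from paraformaldehyde), C=O
Why: In the Casnati–Skattebøl ortho-formylation the magnesium phenoxide delivers formaldehyde to the ortho carbon and a second formaldehyde oxidises the benzylic alkoxide by hydride transfer, and the two ortho positions of 4 are identical by symmetry, so a single salicylaldehyde should result.

Step 3
Reactants: 5 6-hydroxy-2,4-dimethoxy-3-methylbenzaldehyde; 6 isobutene; 7 trimethyl orthoformate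
Product: 10 4,5,7-trimethoxy-2,2,6-trimethylchroman (racemic), via dimethyl acetal 8 (not isolated), via methoxy o-quinone methide cation 9 (not isolated)
Conditions: Sc(OTf)3 (10 mol %), HC(OMe)3 (1.5 equiv), isobutene (5–10 equiv, condensed), CH2Cl2, pressure tube, −20 °C to rt; Et3N quench
Reagents that add atoms: isobutene 6, CC(C)=C; trimethyl orthoformate 7, COC(OC)OC
Why: Sc(OTf)3 catalyses acetalisation of the aldehyde by the orthoformate and then ionises acetal 8 to the aryl(methoxy)carbenium ion 9, the O-protonated form of a C4-methoxy o-quinone methide, which is stabilised by the ortho hydroxyl and the ortho and para methoxy groups. The CH2 terminus of isobutene adds to the cationic carbon (C4–C3) and the resulting tertiary cation is trapped by the neighbouring phenol oxygen (O1–C2), a stepwise polar version of the inverse-electron-demand oxa-Diels–Alder reaction, known as the Lewis-acid-catalysed three-component 4-methoxychroman synthesis from salicylaldehydes, trimethyl orthoformate and alkenes. The pyran ring therefore closes in a formal [4+2] manner, the last event being six-membered ring closure by oxygen capture of the carbocation. The new C4 stereocentre has no controlling element and forms as a racemate, which is acceptable because step 4 turns C4 into a carbonyl carbon. The step needs Markovnikov orientation and the right oxygen: only the orientation that places the gem-dimethyl carbon on oxygen passes through a tertiary cation, and the only free hydroxyl of 5 is the one ortho to the formyl group, next to the unsubstituted carbon that becomes C8.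

Step 4
Reactants: 10 4,5,7-trimethoxy-2,2,6-trimethylchroman
Product: 11 5,7-dimethoxy-2,2,6-trimethylchroman-4-one
Conditions: DDQ (1.3 equiv), CH2Cl2/aq. pH 7 buffer, 0 °C to rt
Reagents that add atoms: water, O
Why: DDQ should abstract the C4 hydride, which is benzylic to a trioxygenated arene and alpha to the methoxy oxygen, and water then hydrolyses the resulting oxocarbenium ion to the aryl ketone (DDQ oxidative cleavage of an electron-rich benzylic ether, the reaction type of PMB removal), which removes the racemic centre and deactivates the ring towards further oxidation.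

Step 5
Reactants: 11 5,7-dimethoxy-2,2,6-trimethylchroman-4-one
Product: 12 5,7-dihydroxy-2,2,6-trimethylchroman-4-one
Conditions: BBr3 (4 equiv), CH2Cl2, −78 °C to rt; then ice/H2O
Reagents that add atoms: none
Why: BBr3-mediated aryl methyl ether cleavage (boron complexation, then bromide attack at the methyl carbon) should free both phenols, the peri 5-methoxy group being helped by chelation to the C4 carbonyl, while any Lewis-acid retro-oxa-Michael opening of the pyranone is self-correcting because the resulting gem-dimethyl enone re-closes on the neighbouring phenol during work-up.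

Step 6
Reactants: 13 2-methylphloroglucinol; 14 isobutyryl chloride
Product: 15 1-(2,4,6-trihydroxy-3-methylphenyl)-2-methylpropan-1-one
Conditions: AlCl3 (4 equiv), PhNO2, rt to 65 °C; then ice/aq. HCl
Reagents that add atoms: isobutyryl chloride 14, CC(C)C(Cl)=O
Why: Friedel–Crafts acylation (O-acylation followed by Fries-type migration under AlCl3) of the very electron-rich triphenol should occur at one of its two symmetry-equivalent free carbons, and the chelated aryl ketone formed is deactivated towards a second acylation.

Step 7
Reactants: 15 1-(2,4,6-trihydroxy-3-methylphenyl)-2-methylpropan-1-one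
Product: 16 1-{3-[(dimethylamino)methyl]-2,4,6-trihydroxy-5-methylphenyl}-2-methylpropan-1-one
Conditions: 37% aq. CH2O (1.05 equiv), 40% aq. Me2NH (1.1 equiv), EtOH, 0 °C to rt
Reagents that add atoms: formaldehyde, C=O; dimethylamine, CNC
Why: The Mannich reaction should aminomethylate the single remaining ring C–H of the acylphloroglucinol, which is ortho/para to three hydroxyl groups, the iminium ion formed from formaldehyde and dimethylamine being the electrophile.

Step 8
Reactants: 12 5,7-dihydroxy-2,2,6-trimethylchroman-4-one; 16 1-{3-[(dimethylamino)methyl]-2,4,6-trihydroxy-5-methylphenyl}-2-methylpropan-1-one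
Product: 18 5,7-dihydroxy-2,2,6-trimethyl-8-{[2,4,6-trihydroxy-3-methyl-5-(2-methylpropanoyl)phenyl]methyl}chroman-4-one (target), via ring A o-quinone methide 17 (not isolated)
Conditions: 12 (1.2 equiv), 1,4-dioxane, 100 °C, N2
Reagents that add atoms: none
Why: On heating, the phenolic Mannich base should lose dimethylamine to give o-quinone methide 17, whose exocyclic CH2 is attacked in a Friedel–Crafts-type conjugate addition by C8 of 12, the only unsubstituted ring carbon and one activated by two ortho oxygens and a para hydroxyl, and rearomatisation gives the methylene-bridged dimer (the Mannich-base route to unsymmetrical bis-acylphloroglucinol methanes).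

Compound list
1 | 2,6-dimethoxytoluene | COc1cccc(OC)c1C | starting material
2 | bis(pinacolato)diboron | CC1(C)OB(OC1(C)C)B1OC(C)(C)C(C)(C)O1 | starting material
3 | 2-(3,5-dimethoxy-4-methylphenyl)-4,4,5,5-tetramethyl-1,3,2-dioxaborolane | COc1cc(B2OC(C)(C)C(C)(C)O2)cc(OC)c1C | intermediate
4 | 3,5-dimethoxy-4-methylphenol | COc1cc(O)cc(OC)c1C | intermediate
5 | 6-hydroxy-2,4-dimethoxy-3-methylbenzaldehyde | COc1cc(O)c(C=O)c(OC)c1C | intermediate
6 | isobutene | CC(C)=C | starting material
7 | trimethyl orthoformate | COC(OC)OC | starting material
8 | 2-(dimethoxymethyl)-3,5-dimethoxy-4-methylphenol | COc1cc(O)c(C(OC)OC)c(OC)c1C | intermediate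
9 | (2-hydroxy-4,6-dimethoxy-5-methylphenyl)(methoxy)methylium, the O-protonated methoxy o-quinone methide | C[O+]=Cc1c(O)cc(OC)c(C)c1OC | intermediate
10 | 4,5,7-trimethoxy-2,2,6-trimethylchroman (racemic at C4) | COC1CC(C)(C)Oc2cc(OC)c(C)c(OC)c21 | intermediate
11 | 5,7-dimethoxy-2,2,6-trimethylchroman-4-one | COc1cc2OC(C)(C)CC(=O)c2c(OC)c1C | intermediate
12 | 5,7-dihydroxy-2,2,6-trimethylchroman-4-one | Cc1c(O)cc2OC(C)(C)CC(=O)c2c1O | intermediate
13 | 2-methylphloroglucinol | Cc1c(O)cc(O)cc1O | starting material
14 | isobutyryl chloride | CC(C)C(Cl)=O | starting material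
15 | 1-(2,4,6-trihydroxy-3-methylphenyl)-2-methylpropan-1-one | CC(C)C(=O)c1c(O)cc(O)c(C)c1O | intermediate
16 | 1-{3-[(dimethylamino)methyl]-2,4,6-trihydroxy-5-methylphenyl}-2-methylpropan-1-one | CC(C)C(=O)c1c(O)c(C)c(O)c(CN(C)C)c1O | intermediate
17 | 3,5-dihydroxy-2-methyl-6-methylidene-4-(2-methylpropanoyl)cyclohexa-2,4-dien-1-one (ring A o-quinone methide) | C=C1C(=O)C(C)=C(O)C(C(=O)C(C)C)=C1O | intermediate
18 | 5,7-dihydroxy-2,2,6-trimethyl-8-{[2,4,6-trihydroxy-3-methyl-5-(2-methylpropanoyl)phenyl]methyl}chroman-4-one | Cc1c(O)c(Cc2c(O)c(C)c(O)c3c2OC(C)(C)CC3=O)c(O)c(C(=O)C(C)C)c1O | target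

Total step count: 8. Longest linear sequence: 6 steps (steps 1, 2, 3, 4, 5 and 8, from 2,6-dimethoxytoluene); the ring A branch (steps 6 and 7) joins at step 8.

Steps most likely to fail

Step 3. Competing cation chemistry could take over: acid-induced oligomerisation of isobutene, tert-butylation of the electron-rich arene, slow capture of the highly stabilised cation by the weakly nucleophilic alkene, and re-ionisation of the C4 methoxy group of the product with loss of methanol or a second alkene addition. The fallback sets out from 5 and forms the same two ring bonds one after the other. Addition of 2-methylallylmagnesium chloride (CH2=C(CH3)CH2MgCl, 3 equiv, THF, −78 to 0 °C) to the aldehyde should give 2-(1-hydroxy-3-methylbut-3-en-1-yl)-3,5-dimethoxy-4-methylphenol F1 (C4–C3 bond). Oxidation of the benzylic alcohol with MnO2 in CH2Cl2 should give 1-(6-hydroxy-2,4-dimethoxy-3-methylphenyl)-3-methylbut-3-en-1-one F2. K2CO3 in MeOH should move the alkene into conjugation, giving 1-(6-hydroxy-2,4-dimethoxy-3-methylphenyl)-3-methylbut-2-en-1-one F3, which closes by oxa-Michael addition of the phenol (O1–C2 bond). The fallback comes back to the route at 11, so step 4 is no longer needed.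

Step 4. Hydride abstraction could occur at the wrong site or stall: the C4–H bond lies near the arene plane when the C4 methoxy group sits pseudo-axial to avoid the peri 5-methoxy group, so oxidation of the C6 methyl group (flanked by two methoxy groups) or acid-induced loss of methanol could compete. The fallback sets out from 10 and replaces hydride abstraction by solvolysis followed by alcohol oxidation. Mild aqueous acid (PPTS, THF/H2O, rt) should exchange the labile benzylic methoxy group for hydroxyl through the same stabilised cation, giving 5,7-dimethoxy-2,2,6-trimethylchroman-4-ol F4. MnO2 in CH2Cl2 (or Dess–Martin periodinane) should then oxidise this benzylic alcohol, and the fallback comes back to the route at 11.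

Step 8. The quinone methide could be consumed unproductively: slow loss of dimethylamine from the strongly hydrogen-bonded, acyl-substituted Mannich base, O-alkylation, self-oligomerisation, and amine-mediated scrambling of the methylene bridge to symmetric dimers. The fallback sets out from 12 and reverses the roles of the two rings. Mannich aminomethylation of 12 at C8 (aq. CH2O, aq. Me2NH, EtOH, rt) should give 8-[(dimethylamino)methyl]-5,7-dihydroxy-2,2,6-trimethylchroman-4-one F5. Heating F5 with ketone 15 in dioxane should generate 5-hydroxy-2,2,6-trimethyl-8-methylidene-2,3-dihydrochromene-4,7-dione F6 (the ring B o-quinone methide), which is captured by the one free ring carbon of 15. The fallback comes back to the route at 18.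

Further compounds
F1 | step 3 | 2-(1-hydroxy-3-methylbut-3-en-1-yl)-3,5-dimethoxy-4-methylphenol (racemic) | COc1cc(O)c(C(O)CC(C)=C)c(OC)c1C
F2 | step 3 | 1-(6-hydroxy-2,4-dimethoxy-3-methylphenyl)-3-methylbut-3-en-1-one | COc1cc(O)c(C(=O)CC(C)=C)c(OC)c1C
F3 | step 3 | 1-(6-hydroxy-2,4-dimethoxy-3-methylphenyl)-3-methylbut-2-en-1-one | COc1cc(O)c(C(=O)C=C(C)C)c(OC)c1C
F4 | step 4 | 5,7-dimethoxy-2,2,6-trimethylchroman-4-ol (racemic) | COc1cc2OC(C)(C)CC(O)c2c(OC)c1C
F5 | step 8 | 8-[(dimethylamino)methyl]-5,7-dihydroxy-2,2,6-trimethylchroman-4-one | Cc1c(O)c(CN(C)C)c2OC(C)(C)CC(=O)c2c1O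
F6 | step 8 | 5-hydroxy-2,2,6-trimethyl-8-methylidene-2,3-dihydrochromene-4,7-dione | C=C1C(=O)C(C)=C(O)C2=C1OC(C)(C)CC2=O
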